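**Compound numbering used throughout**
1 4'-(benzyloxy)acetophenone · 2 diethyl carbonate · 3 ethyl 3-[4-(benzyloxy)phenyl]-3-oxopropanoate · 4 ethyl 3-[4-(benzyloxy)phenyl]-3-oxo-2-(pivaloyloxy)propanoate (racemic) · 5 phloroglucinol · 6 α-pivaloyloxy aroylketene · 7 C-acylated triketone · 8 3-O-pivaloyl flavonol · 9 kaempferol 4'-benzyl ether · 10 dipotassium 4'-O-benzylkaempferol 3,7-disulfate · 11 dipotassium kaempferol 3,7-disulfate · 12 kaempferol 3,7-di-O-sulfate (target)

## Analysis of the target

The target is a flavonol. Ring A (C4a, C5, C6, C7, C8, C8a) is fused to the γ-pyranone ring C (O1, C2, C3, C4), and a 4-hydroxyphenyl ring B sits on C2. All fifteen skeletal carbons are sp2 and there is no stereocentre and no hindered axis, so the difficulty is purely one of regiochemistry among four oxygen functions. O3 (the enol oxygen of ring C) and O7 carry hydrogen sulfate groups, while O5–H (hydrogen-bonded to C4=O) and O4'–H are free. The chelated O5–H is the least reactive hydroxyl and protects itself. O4'–H is about as acidic and nucleophilic as O7–H and is more easily sulfated than O3–H, so it has to stay masked until both sulfates are in place. The aryl and enol sulfate monoesters tolerate base and hydrogenolysis but solvolyse under acid and heat, and the free acid form is autocatalytically labile. They also make every intermediate after sulfation very polar, so few steps may follow. The C5 oxygen undermines the textbook oxidative cyclisation of a chalcone, because a 6'-substituted 2'-hydroxychalcone tends to close to the five-membered aurone. Ring A carries oxygen at C8a (O1), C5 and C7, which is the 1,3,5-pattern of the threefold-symmetric triphenol 5. Ring C places an acyl carbon (C4) and an aryl-bearing enol-ether carbon (C2) in a 1,3-relationship around the oxygenated C3, which is the pattern of an α-oxygenated aroylketene.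

## Retrosynthetic reasoning

**12 ⇒ 11 ⇒ 10 (O–H and O4'–CH2Ph).** The free acid is generated last from its dipotassium salt 11, which is the stable form. 11 comes from 10 by cleaving the single benzyl–O4' bond. This is the only protecting group of the route, and hydrogenolysis is chosen because sulfate monoester anions survive it.

**10 ⇒ 9 (O3–S and O7–S).** Both sulfur–oxygen bonds are made in one sulfation of 9. The cut is placed here because in 9 the selectivity problem is already solved by structure: O4' is blocked, O5–H is chelated, and only O3–H and O7–H remain. The forward reaction has to sulfate the sluggish O3–H without reaching O5–H.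

**9 ⇒ 8 ⇒ 7 ⇒ 5 + 6 (C4–C4a and O1–C2, the key disconnection).** Ring C is cut at its two bonds to ring A, which separates the molecule into the unprotected triphenol 5 and the three-carbon unit 6 carrying ring B. Each of the three carbons of 6 is already at its final oxidation level: ketene carbon for C4, acyloxy-bearing carbon for C3, aryl ketone for C2. This cut is preferred because the equivalence of all positions of 5 removes any regiochemical question, and because the two hydroxyls of 5 not used in the annulation become the free 5-OH and 7-OH without protection. The forward reaction must C-acylate 5 with the ketene carbon of 6 (giving 7), close O1 onto the aryl ketone with dehydration (giving 8), and release O3–H by aminolysis of the acyl group (giving 9).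

**6 ⇒ 4 ⇒ 3 (ketene from ester; C2–O of the keto ester).** The ketene 6 is not made separately; it is released thermally from the β-keto ester 4 by loss of the ester alcohol. The α-oxygen of 4 is introduced on 3 by electrophilic acyloxylation of the 1,3-dicarbonyl. A pivalate is chosen because it is removable in the presence of the benzyl ether and is the acyl group least prone to migrate.

**3 ⇒ 1 + 2 (C–C of the β-keto ester).** A Claisen-type ethoxycarbonylation of the methyl ketone 1 with carbonate 2 supplies the carbon that becomes C4.

## Alternatives that were turned down

**Alternative 1:** the textbook chalcone route. The disconnection is C2–C3 by aldol condensation, then O1–C2 and C3–O by Algar–Flynn–Oyamada oxidation. The forward key step treats the 2'-hydroxy-4',6'-bis(methoxymethoxy)chalcone A1 with alkaline peroxide and should give the protected flavonol A3. It was turned down for two reasons.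
- The 6'-oxygen of A1 (the future C5–O) twists the aryl ketone out of plane and steers the phenoxide to the α-carbon (5-exo), so the aurone A2 is the expected main product. The step that is meant to build ring C therefore builds the wrong ring.
- Ring A cannot face alkaline peroxide unprotected, so two acetal groups have to be put on and taken off. The sequence comes to about seven steps around a compromised key step.

**Alternative 2:** a three-component palladium-catalysed carbonylative alkynylation–cyclisation. The iodophenol A4, CO and the ring-B terminal arylalkyne are joined, cutting C4–C4a, C3–C4 and O1–C2, to give the flavone A5. C3–H is then oxidised with a dioxirane to reach A3. It was turned down on three structural grounds.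
- The key step delivers ring C at the wrong oxidation level (C3–H), so a separate oxidation on a fully protected substrate is needed.
- A4 requires desymmetrisation of ring A (two protections and one regiodefined iodination), which discards the symmetry the target offers.
- The intermediate ynone can close 5-exo to an aurone as well as 6-endo.
The count is eight or more steps.

**Alternative 3:** an Auwers-type ring enlargement, which changes the skeleton. The aurone A6 is assembled by aldol condensation of the ring-A benzofuranone with the ring-B aldehyde. Halogenation of its exocyclic alkene followed by hydroxide is meant to break O1–C2 of the five-membered ring and re-close O1 onto the benzylic carbon to give 9. The idea is attractive because it turns the aurone preference into an asset. It was turned down for three reasons.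
- The electrophilic halogen would attack C5 and C7 of the phloroglucinol-type ring of A6 before the electron-poor exocyclic alkene, so ring A would again need protection.
- Elimination back to a haloaurone competes with ring enlargement.
- It needs three operations for what step 3 does in one.

Key step: step 3

Remark: the target has no stereocentre, so "single enantiomer" needs no control; it is taken as the free bis(hydrogen sulfate) as drawn, with the dipotassium salt 11 as the storage form.

## Route

**Step 1**
Reactants: 1 4'-(benzyloxy)acetophenone; 2 diethyl carbonate
Product: 3 ethyl 3-[4-(benzyloxy)phenyl]-3-oxopropanoate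
Conditions: NaH (2.5 equiv), 2 (3 equiv), toluene, 110 °C; AcOH quench
Reagents that add atoms: none
Why: Claisen-type C-ethoxycarbonylation of the ketone enolate by the carbonate; it is driven to completion by deprotonation of the β-keto ester product, and the benzyl ether is inert to hydride base.

**Step 2**
Reactants: 3 ethyl 3-[4-(benzyloxy)phenyl]-3-oxopropanoate
Product: 4 ethyl 3-[4-(benzyloxy)phenyl]-3-oxo-2-(pivaloyloxy)propanoate (racemic)
Conditions: PhI(OPiv)2 (1.2 equiv), PivOH (3 equiv), MeCN, 40 °C
Reagents that add atoms: [bis(pivaloyloxy)iodo]benzene CC(C)(C)C(=O)OI(OC(=O)C(C)(C)C)c1ccccc1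
Why: Hypervalent iodine(III) α-acyloxylation of a 1,3-dicarbonyl: the enol attacks iodine and carboxylate displaces iodobenzene at the α-carbon. The product is more hindered and enolises less, which should hold the reaction at the mono-acyloxy stage. The new stereocentre is formed racemic and becomes sp2 in step 3.

**Step 3**
Reactants: 4 ethyl 3-[4-(benzyloxy)phenyl]-3-oxo-2-(pivaloyloxy)propanoate; 5 phloroglucinol (anhydrous)
Product: 9 kaempferol 4'-benzyl ether [2-(4-benzyloxyphenyl)-3,5,7-trihydroxy-4H-chromen-4-one], via α-pivaloyloxy aroylketene 6 (not isolated), via C-acylated triketone 7 (not isolated), via 3-O-pivaloyl flavonol 8 (not isolated)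
Conditions: 5 (1.5 equiv), Ph2O, 230 °C, N2 sweep (−EtOH), 1 h; then 7 M NH3 in MeOH, 40 °C, N2
Reagents that add atoms: none
Why: On heating, the enol form of 4 loses ethanol through a six-membered transition state and gives the α-pivaloyloxy aroylketene 6, which is trapped by 5; O-acylation is reversible at this temperature (the aryl ester re-forms 6) whereas C-acylation through the keto tautomer of 5 is not, so material drains to triketone 7 and the C4–C4a bond is made. The ortho hydroxyl of 7 then adds to the aryl ketone carbonyl (6-exo-trig hemiketalisation) and water is lost, which makes the O1–C2 bond, closes ring C and gives 8; ammonia in methanol finally cleaves the activated enol pivalate (and any pivalate that has moved to a phenol) to give 9. The closest known reaction type is the thermal, catalyst-free chromone condensation of phenols with β-keto esters (Mentzer pyrone synthesis, with the Simonis-type chromone outcome), which is established for 5 with aroylacetates; only the α-acyloxy substituent is new. No stereocentre is formed, since the racemic centre of 4 and 7 becomes sp2. Regiochemistry needs no control because the three C–H and the three O–H positions of 5 are equivalent, so the annulation automatically leaves the free 5- and 7-hydroxyls. Chromone rather than coumarin connectivity is secured by the acid-free conditions: the ketene carbon is the only strong electrophile, and the p-alkoxyaryl ketone is too deactivated for an uncatalysed hydroxyalkylation of 5. A second annulation is held back by the new C4 carbonyl, which deactivates ring A, and by the excess of 5. Pivaloyl is chosen over acetyl because its bulk slows the 1,2-acyl shift across the enediol, transacylation to 5 and 5-exo displacement of carboxylate by the phenol; the benzyl ether is thermally stable here in the absence of strong acid.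

**Step 4**
Reactants: 9 kaempferol 4'-benzyl ether
Product: 10 dipotassium 4'-O-benzylkaempferol 3,7-disulfate
Conditions: Me3N·SO3 (8 equiv), Et3N (10 equiv), DMA, 65 °C, HPLC control; then 1 M KOH/MeOH to pH 9, 0 °C; C18 or Sephadex LH-20
Reagents that add atoms: sulfur trioxide–trimethylamine complex C[N+](C)(C)S(=O)(=O)[O-]; potassium hydroxide [K+].[OH-]
Why: O-Sulfonation of phenolic and enolic hydroxyls with an amine–sulfur trioxide complex. The acidic 7-OH and the 3-OH should react, while the 5-OH stays free under conventional heating because it is locked in a hydrogen bond to C4=O, and O4' is blocked as the benzyl ether. Potassium hydroxide only exchanges the ammonium counter-ions; sulfate monoester anions are stable to it.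

**Step 5**
Reactants: 10 dipotassium 4'-O-benzylkaempferol 3,7-disulfate
Product: 12 kaempferol 3,7-di-O-sulfate (target), via dipotassium kaempferol 3,7-disulfate 11 (not isolated)
Conditions: H2 (1 atm), 10% Pd/C, MeOH–H2O 4:1, 25 °C; filter, evaporate; then H2SO4 (1.00 equiv), MeOH–H2O 9:1, 0 °C, filter off K2SO4, dilute with water, freeze-dry
Reagents that add atoms: none
Why: Hydrogenolysis of the benzyl aryl ether over palladium; sulfate monoester anions are neither cleaved nor catalyst poisons, and the tetrasubstituted, cross-conjugated C2=C3 bond of a flavonol should not be reduced at 1 atm. One equivalent of sulfuric acid then protonates both sulfates while potassium sulfate precipitates from cold aqueous methanol, so the free acid is obtained without excess mineral acid. Salt 11 can be kept instead if the acid is not needed at once.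

## Compound list

1 | 4'-(benzyloxy)acetophenone | CC(=O)c1ccc(OCc2ccccc2)cc1 | starting material
2 | diethyl carbonate | CCOC(=O)OCC | starting material
3 | ethyl 3-[4-(benzyloxy)phenyl]-3-oxopropanoate | CCOC(=O)CC(=O)c1ccc(OCc2ccccc2)cc1 | intermediate
4 | ethyl 3-[4-(benzyloxy)phenyl]-3-oxo-2-(pivaloyloxy)propanoate (racemic) | CCOC(=O)C(OC(=O)C(C)(C)C)C(=O)c1ccc(OCc2ccccc2)cc1 | intermediate
5 | phloroglucinol (benzene-1,3,5-triol) | Oc1cc(O)cc(O)c1 | starting material
6 | α-pivaloyloxy aroylketene [3-(4-benzyloxyphenyl)-3-oxo-2-(pivaloyloxy)prop-1-en-1-one] | O=C=C(OC(=O)C(C)(C)C)C(=O)c1ccc(OCc2ccccc2)cc1 | intermediate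
7 | 1-[4-(benzyloxy)phenyl]-2-(pivaloyloxy)-3-(2,4,6-trihydroxyphenyl)propane-1,3-dione (racemic) | CC(C)(C)C(=O)OC(C(=O)c1ccc(OCc2ccccc2)cc1)C(=O)c1c(O)cc(O)cc1O | intermediate
8 | 2-[4-(benzyloxy)phenyl]-5,7-dihydroxy-4-oxo-4H-chromen-3-yl pivalate | CC(C)(C)C(=O)Oc1c(-c2ccc(OCc3ccccc3)cc2)oc2cc(O)cc(O)c2c1=O | intermediate
9 | kaempferol 4'-benzyl ether [2-(4-benzyloxyphenyl)-3,5,7-trihydroxy-4H-chromen-4-one] | O=c1c(O)c(-c2ccc(OCc3ccccc3)cc2)oc2cc(O)cc(O)c12 | intermediate
10 | dipotassium 4'-O-benzylkaempferol 3,7-disulfate | O=c1c(OS(=O)(=O)[O-])c(-c2ccc(OCc3ccccc3)cc2)oc2cc(OS(=O)(=O)[O-])cc(O)c12.[K+].[K+] | intermediate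
11 | dipotassium kaempferol 3,7-disulfate | O=c1c(OS(=O)(=O)[O-])c(-c2ccc(O)cc2)oc2cc(OS(=O)(=O)[O-])cc(O)c12.[K+].[K+] | intermediate
12 | kaempferol 3,7-di-O-sulfate | O=c1c(OS(=O)(=O)O)c(-c2ccc(O)cc2)oc2cc(OS(=O)(=O)O)cc(O)c12 | target

## Step count and least certain steps

Total step count: 5. Longest linear sequence: 5 steps (1 → 3 → 4 → 9 → 10 → 12); 2 and 5 enter as single-step partners.

**Step 3 (key step).** The pivaloyl group may shift thermally across the enediol of 4 or 6, or transfer to 5. Either process exposes the α-hydroxyl, after which the three-carbon unit can fragment or alkylate 5 through a keto-ester carbonyl. Alternatively, in 7 the phenol may displace pivalate 5-exo and close a five-membered ring instead of the pyranone. The fallback forms the C3–O bond after ring C instead of carrying it through the annulation. It sets out from 3 and 5 and returns to the route at 9.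
- 3 and 5 are condensed thermally as such (Ph2O, 240 °C, the parent case of this reaction) to give 4'-O-benzylapigenin F1.
- MOMCl/NaH in DMF caps both phenols to give the 5,7-bis(methoxymethyl) ether F2.
- Dimethyldioxirane in acetone/CH2Cl2 epoxidises C2=C3 to the racemic 2,3-epoxide F3.
- Catalytic TsOH opens and tautomerises F3 to the 3-hydroxyflavone F4.
- HCl in methanol removes both acetal groups and gives 9.

**Step 4.** Sulfation of the hydrogen-bonded, hindered 3-OH may stall at the 7-monosulfate, or forcing may start sulfation at the 5-OH. Isolation of the very polar salts may also cost material. The fallback replaces direct sulfation by protected sulfate diesters; it sets out from 9 and returns at 10.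
- 9 is treated with 2,2,2-trichloroethyl chlorosulfate (2.4 equiv), Et3N and DMAP in THF to give the neutral bis(2,2,2-trichloroethyl sulfate) diester F5, which can be purified on silica and whose stoichiometry is easy to control.
- Zn/HCO2NH4 in methanol removes both trichloroethyl groups by reductive β-elimination and leaves the diammonium 4'-O-benzylkaempferol 3,7-disulfate F6.
- Evaporation with aqueous K2CO3 exchanges the cation and gives 10.

**Step 2.** The iodine(III) reagent may acyloxylate twice or cleave the 1,3-dicarbonyl oxidatively (retro-Claisen of the activated α-position). The fallback makes the C–O bond by carbenoid O–H insertion instead of electrophilic oxidation; it sets out from 3 and returns at 4.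
- Diazo transfer (p-acetamidobenzenesulfonyl azide, Et3N, MeCN) gives the α-diazo keto ester F7.
- Rh2(OAc)4 (1 mol %) with pivalic acid in CH2Cl2 at 40 °C inserts the carbenoid into the acid O–H bond and gives 4.

**Step 5.** The enol 3-O-sulfate may be lost by solvolysis while the free acid is in methanol or is being concentrated. The fallback avoids soluble mineral acid and methanol; it sets out from 11, returns at 12 and makes no new compound (F0). An aqueous solution of 11 is passed through a sulfonic acid resin in its H+ form at 0–4 °C and the eluate is freeze-dried directly.

## Further compounds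

F1 | step 3 | 4'-O-benzylapigenin [2-(4-benzyloxyphenyl)-5,7-dihydroxy-4H-chromen-4-one] | O=c1cc(-c2ccc(OCc3ccccc3)cc2)oc2cc(O)cc(O)c12
F2 | step 3 | 2-[4-(benzyloxy)phenyl]-5,7-bis(methoxymethoxy)-4H-chromen-4-one | COCOc1cc(OCOC)c2c(=O)cc(-c3ccc(OCc4ccccc4)cc3)oc2c1
F3 | step 3 | 2-[4-(benzyloxy)phenyl]-2,3-epoxy-5,7-bis(methoxymethoxy)chroman-4-one (racemic, one enantiomer drawn) | COCOc1cc(OCOC)c2c(c1)O[C@@]1(c3ccc(OCc4ccccc4)cc3)O[C@H]1C2=O
F4 | step 3 | 2-[4-(benzyloxy)phenyl]-3-hydroxy-5,7-bis(methoxymethoxy)-4H-chromen-4-one | COCOc1cc(OCOC)c2c(=O)c(O)c(-c3ccc(OCc4ccccc4)cc3)oc2c1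
F5 | step 4 | 4'-O-benzylkaempferol 3,7-bis(2,2,2-trichloroethyl sulfate) | O=c1c(OS(=O)(=O)OCC(Cl)(Cl)Cl)c(-c2ccc(OCc3ccccc3)cc2)oc2cc(OS(=O)(=O)OCC(Cl)(Cl)Cl)cc(O)c12
F6 | step 4 | diammonium 4'-O-benzylkaempferol 3,7-disulfate | O=c1c(OS(=O)(=O)[O-])c(-c2ccc(OCc3ccccc3)cc2)oc2cc(OS(=O)(=O)[O-])cc(O)c12.[NH4+].[NH4+]
F7 | step 2 | ethyl 3-[4-(benzyloxy)phenyl]-2-diazo-3-oxopropanoate | CCOC(=O)C(=[N+]=[N-])C(=O)c1ccc(OCc2ccccc2)cc1
F0 | step 5 | none | none
A1 | alternative 1 | (E)-4-(benzyloxy)-2'-hydroxy-4',6'-bis(methoxymethoxy)chalcone | COCOc1cc(O)c(C(=O)/C=C/c2ccc(OCc3ccccc3)cc2)c(OCOC)c1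
A2 | alternative 1 | (Z)-2-[4-(benzyloxy)benzylidene]-4,6-bis(methoxymethoxy)benzofuran-3(2H)-one | COCOc1cc(OCOC)c2c(c1)O/C(=C\c1ccc(OCc3ccccc3)cc1)C2=O
A3 | alternative 1 | 2-[4-(benzyloxy)phenyl]-3-hydroxy-5,7-bis(methoxymethoxy)-4H-chromen-4-one | COCOc1cc(OCOC)c2c(=O)c(O)c(-c3ccc(OCc4ccccc4)cc3)oc2c1
A4 | alternative 2 | 2-iodo-3,5-bis(methoxymethoxy)phenol | COCOc1cc(O)c(I)c(OCOC)c1
A5 | alternative 2 | 2-[4-(benzyloxy)phenyl]-5,7-bis(methoxymethoxy)-4H-chromen-4-one | COCOc1cc(OCOC)c2c(=O)cc(-c3ccc(OCc4ccccc4)cc3)oc2c1
A6 | alternative 3 | (Z)-2-[4-(benzyloxy)benzylidene]-4,6-dihydroxybenzofuran-3(2H)-one | Oc1cc(O)c2c(c1)O/C(=C\c1ccc(OCc3ccccc3)cc1)C2=O
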